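The numbers were set for the occasion; what happens was integrated by code.

Slowness costs your arithmetic nothing in this flask: steps 1 to 3 all carry the same factor of free partner, so a sluggish partner stretches the time axis of those steps and leaves their order of events as it is.

starting material 1.0 M; partner 2.50 M; capture agent 0.0200 M; time 10 h

    starting material + partner → single product + released group (k1 = 0.143 /M/min)
    partner + single product → double product + released group (k2 = 0.104 /M/min)
    partner + double product → triple product + released group (k3 = 0.328 /M/min)
    partner + released group ⇌ idle adduct, settled at all times (K4 = 0.95 /M)
    single product + capture agent → trapped intermediate (k5 = 0.0285 /M/min)

- part of the starting material that has reacted at 10 h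
- share of the unused partner that is free and not bound as idle adduct, at 10 h

- what is said of released group includes idle adduct
- run time (flask): 10 h

So follow one molecule of starting material on a clock x, which is k1 times the integral of free partner over time. It survives to x with chance a = exp(−x). Once it is single product, it moves on at a relative speed given by the selectivity factor σ, step 2's constant over step 1's, 0.727. The single product fraction is then a to the power σ, minus a, divided by one minus σ. The last step runs at 2.29 on the same clock. Each molecule bills 1, 2 or 3 partners as single, double or triple product, and the budget per starting material is 2.50.

- Clock 3: starting material 4.98%, single product 23.1%, double product 8.98%, bill 2.30.
- Clock 4: starting material 1.83%, single product 13.3%, double product 5.51%, bill 2.62.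

The first row stays under budget and the second overruns it, so the partner is the limiting reagent and the clock stops between the rows, at about 3.62. That makes my conversion 97.3%. I drop capture here, since at the charged amounts single product has a half-life of 20 h by step 5, far longer than the 1.9 min of starting material by step 1. Released group ends near 2.50 M, so my free share is 29.6%.

The forecast gives 97.1% reacted and 29.6% free: “The partner is short of the three equivalents needed”. The simulation gives 97.2% reacted and 29.6% free.

In this flask, with partner at 0% at 10.0 h, single product has a half-life by step 2 of 94 d, far longer than the 10 h run. At 0.0403 h in the same flask, starting material had a half-life of 0.054 h by step 1. In this flask, the 2.78% of starting material left puts the selectivity rule at 16.9%, against 17.5% read as single product plus trapped intermediate. In the neighbour flask with 1.7 M of starting material, 19.9% left gives 40.4%, against 40.5% read there.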